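The tempting half-life of 4.95 s is a trap: it holds second end groups at their charge, yet they fall one for one with first end groups.

first end groups 1.0 M; second end groups 1.00 M; time 15 s

- average number of monomer units in a chain (unreacted monomers counted as chains of one) at 15 s
- part of the first end groups that has reacted at 15 s

- each molecule carries two end groups: a chain counts once for every two ends that are left, dead ends included; the units are half of the end groups of the two monomers charged
- run time (flask): 15 s

First end groups and second end groups join into links and by-product with forward constant k = 0.14 L mol⁻¹ s⁻¹ and equilibrium constant K = 130. The charges are equal, so the first end groups left equal the second end groups left. That amount also counts the chains, so chain length is the charge divided by it.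

This reckoning writes the balance of first end groups in two ways. Dropping the way back, the inverse of first end groups grows steadily:

chain length = 1 + k · charge · t = 3.10, reacted 67.7 %

Keeping the way back brings in the turning time T, the time the forward line needs to reach the equilibrium ceiling of chain length, 12.4: T = √K/(k · charge) = 81.4 s. With it the balance integrates exactly:

chain length = 1 + √K · tanh(t/T) = 3.08, reacted 67.5 %

The forward way cheats, reading higher by 0.0200, but the gap stays small because the run is shorter than the turning time. The reckoning commits to the second way.

The forecast gave 3.08 and 67.5 %, level with this reckoning, holding that “the reverse reaction trims this only slightly”.

The flask gives 3.08 and 67.5 %.

    first end groups + second end groups ⇌ links + by-product (K1 = 130, k1 = 0.14 L mol⁻¹ s⁻¹)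

In this flask, links rose to 51.1 % by 7.50 s and 67.5 % by 15.0 s, while first end groups fell to 32.5 %. Its run covered 0.184 of the turning time. The flask left until 25 s covers 0.307 of it, and there the turning-time line gives a chain length of 4.40, the forward line 4.50. That flask held 22.8 % first end groups and 77.2 % links at 25.0 s, with a chain length of 4.39.

The numbers of this flask are assumed; the result is computed.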